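## The problem

The target is an oxane (ring atoms O1, C2–C6) with a 4-hydroxyphenyl group on C2, an (E)-3-(4-hydroxyphenyl)allyl arm on C3 and, on C5, an exocyclic carbinol carbon C7 that carries the third 4-hydroxyphenyl group. C4 and C6 are plain methylenes. Four stereocentres must be set, (2R,3S,5R) in the ring and (R) at C7, and all three ring substituents lie on one face. Only C5 and C7 are directly bonded, so C7 can control C5 if both are tied into a temporary ring. C2 and C3 are remote from C7 and can be governed from C5 only if the oxane is folded, as in a cis-fused bicycle with one open face. The groups that will not survive rough treatment are the two para-oxygenated benzylic C–O bonds (the C2–O1 ether and the C7 carbinol), which ionise towards quinone methides in acid and cleave under hydrogenolysis, and the 4-hydroxystyrene unit, which cannot be present during a hydrogenation. The phenols must therefore be released last, without acid or reductant. The feature that opens a short route is that C5 carries both C6 (bonded to O1) and C7 (bonded to oxygen and aryl). C6=C5–C7(O)Ar is the enol ether edge of a 4-aryl-4H-1,3-dioxin whose CH2 group links the C7 oxygen to an oxygen on C6, and O1=C2–C3=C4 is an aryl α-methylene ketone; a [4+2] union of the two forms C4–C5 and O1–C6 and closes the oxane.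

## Retrosynthesis

**22 from 21.** No skeletal bond is cut; the three phenols are masked as pivalates in 21. Acyl groups are preferred to silyl ethers because an acyloxy substituent makes the aryl rings poor cation stabilisers. This protects the C2–O1 and C7–O bonds in every Lewis-acid step and protects the allylic, benzylic C–O bond of the dioxin. Benzyl ethers are excluded by the alkene. The forward step is a mild methanolysis.

**21 from 19.** The C6 methylene and the free C7 hydroxyl of 21 are reconnected through an O–CH2–O bridge, giving the cis-fused acetal 19 (C6–H becomes C6–O). The alternative, a lactol at C6 with free C7–OH, is a β-hydroxy aldehyde in its open form and invites retro-aldol, dehydration and C5 epimerisation. The acetal in 19 masks both functions. The forward step must cleave only the bond from C6 to the formal oxygen and deliver hydride to C6.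

**19 from 18 and 2.** The arm's C=C bond is cut by Julia–Kocienski logic into the tetrazolyl sulfone 18 and aldehyde 2, the same aldehyde that opens the dioxin arm. The reverse polarity (side-chain aldehyde plus benzylic phosphonate) would need a terminal oxygen carried and differentiated from three phenols. The sulfone instead comes from the primary chloride already present in ketone 11, through sulfide 16 from chloride 15. The forward reaction must be E-selective and the base must spare the aryl esters.

**15 from 14.** Removing the C2–H and C3–H bonds gives the tetrasubstituted aryl enol ether 14. Setting C2 and C3 by addition to this bond is preferred over setting them during ring formation because the fused dioxane of 14 blocks one face. The forward step needs syn delivery of hydrogen to the open face without benzylic hydrogenolysis. Precursor 14 has only the stereocentres made in the cycloaddition.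

**14 from 10 and 13.** C4–C5 and O1–C6 are cut together. This is the only cut that removes the ring and two ring bonds at once and returns two fragments of similar size: enone 13 (O1=C2–C3=C4) and dioxin 10 (C6=C5, with C7 and its aryl group). The single stereocentre of 10 has to control the face of its double bond, and the enone has to prefer the enol ether over itself.

**13 from 12 from 11.** The exocyclic methylene is cut by Mannich-type methylenation to ketone 12, the pivalate of commercial 11. The chloride of 11 is kept as the handle for the arm, so no displacement or extra protection is needed.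

**10 from 8, 7 and 6.** The enol ether C=C is traced to lactol 8 (loss of water), 8 to lactone 7, and the acetal CH2 of 7 to β-hydroxy acid 6. Bridging a 1-aryl-1,2,3-triol and eliminating the middle hydroxyl would face three competing acetals and two directions of elimination. Here only two oxygens can be bridged and the elimination can go only one way.

**6 from 4, 2 and 1.** The acid is the oxidative-cleavage product of homoallylic alcohol 4. The C–C bond next to the carbinol is cut to aldehyde 2 and an allyl nucleophile, and 2 is the pivalate of 1. The forward allylation must be enantioselective, because this centre becomes C7 and is the source of all absolute configuration.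

## Roads not taken

**Alternative 1:** The cut is at C2–C3 and C5–C7, the two aldol bonds of a hidden C2-symmetric chain ArCH(O)–C3–C4–C5–CH(O)Ar. C6 and the first carbon of the arm are written as the carboxyl carbons of the glutaryl bis(N-acyloxazolidinone) A1. Soft enolisation of A1 at both ends (MgCl2, Et3N, Me3SiCl) and addition to two molecules of aldehyde A2 would give the bis(anti-aldol) adduct A3.
- Merits: all four stereocentres in one auxiliary-controlled step from an achiral diacid, no hydrogenation, and a free desymmetrisation, since lactonisation of either hydroxyl onto the distal acyl group gives the same δ-lactone. In stereocentre economy this is better than the chosen plan, which needs three stereo-determining steps (2, 9 and 10).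
- Weak points: no ring is closed. One carboxyl carbon must become the C6H2–O ether beside two electron-rich benzylic carbinols. The other must become a CH2 bonded to a vinyl carbon, which requires full reduction and an sp3–sp2 coupling at a β-branched primary centre. The second aldol must also proceed next to the first aldolate without retro-aldol.
- Against it, the chosen plan makes the ring and both ring bonds in the key step, carries no excess oxidation state, and grows the arm from an unhindered primary chloride.

**Alternative 2:** The cut is the two C–C bonds of ring A, the C2 aryl group, grown last on the C2-ethynyl oxane A4. CoBr2(dppe) (dppe = 1,2-bis(diphenylphosphino)ethane) with Zn and ZnI2 would join A4 and diene A5 in a [4+2] cycloaddition, and DDQ would aromatise the adduct to A6.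
- Merits: the ionisable C2 benzylic ether does not exist until the last C–C step, and ring A arrives as a free phenol distinct from the others. In protecting-group logic for C2 this is as good as or better than the chosen plan.
- Weak points: the step makes no stereocentre and not the oxane. All four stereocentres and the cis 2,3,5-pattern must already be in A4, so the central problem is moved, not solved. The oxygen of A5 must end para to C2. DDQ would meet a doubly activated allylic/benzylic CH2 and a silyloxybenzylic ether in A6.
- The chosen plan uses its key step on the ring and its stereocentres, and pays with pivalate protection to tame the C2 ether.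

**Alternative 3:** The cut is at C2–C3 and O1–C6. Under the chiral trivalent chromium Lewis acid CrCl(salen) (salen = (R,R)-N,N'-bis(3,5-di-tert-butylsalicylidene)cyclohexane-1,2-diaminate), aldehyde A2 and the (1E,3Z)-diene A7, which already carries the cinnamyl arm, would undergo an endo [4+2] cycloaddition. Acid work-up (CF3CO2H) would give the 2,3-cis dihydropyranone A8.
- Merits: catalytic absolute control, C2 and C3 set cis directly, and the arm in place from the start, so neither the face-selective hydrogenation (step 10) nor the late olefination (step 13) is needed. On these points it is better than the chosen plan.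
- Weak points: A8 has a C4 carbonyl that the target lacks and nothing on C5. The C5–C7 bond and both of its stereocentres would have to be added by an aldol on the pyranone, and C4 then deoxygenated beside a styrene. C3 is α to the ketone and can epimerise to the trans isomer. A2 is an electron-rich, sluggish heterodienophile, and the Z-substituted diene A7 is hard to obtain pure.
- Against it, the chosen plan delivers C4 as a methylene, builds the C5–C7 relationship with the ring, and has no epimerisable centre.

Key step: step 9

Assumption: the drawn structure is read as (2R,3S,5R) in the oxane and (R) at C7, with the C2 aryl group, the C3 arm and the C5 substituent all cis. Oxane numbering of the target (O1, C2–C6, C7) is used in the text; descriptors of intermediates follow their own numbering and priorities.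

## Route

Step 1
Reactants: 1 4-hydroxybenzaldehyde
Product: 2 4-formylphenyl pivalate
Conditions: t-BuCOCl, Et3N, DMAP (cat.), CH2Cl2, 0 °C → rt
Reagents that add atoms: pivaloyl chloride, CC(C)(C)C(=O)Cl
Why: O-acylation of the phenol under nucleophilic catalysis; the aldehyde is untouched, and the hindered, electron-withdrawing pivalate stays in place until the last step.

Step 2
Reactants: 2 4-formylphenyl pivalate
Product: 4 4-[(1R)-1-hydroxybut-3-en-1-yl]phenyl pivalate, via O-boryl ether 3 (not isolated)
Conditions: allylB(pin) (1.2 equiv), (R)-TRIP (5 mol%; (R)-3,3'-bis(2,4,6-triisopropylphenyl)-1,1'-binaphthalene-2,2'-diyl hydrogen phosphate), toluene, 4 Å MS, −30 °C; aq. NaHCO3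
Reagents that add atoms: allylboronic acid pinacol ester, C=CCB1OC(C)(C)C(C)(C)O1
Why: chiral phosphoric acid-catalysed allylboration of an aromatic aldehyde through a closed chair transition state with the acid bound to the boronate oxygen; the (R)-acid should expose the Re face and give the (R)-carbinol that becomes C7, and the O-boryl ether 3 is hydrolysed on work-up.

Step 3
Reactants: 4 4-[(1R)-1-hydroxybut-3-en-1-yl]phenyl pivalate
Product: 6 (3R)-3-hydroxy-3-[4-(pivaloyloxy)phenyl]propanoic acid, via β-hydroxy aldehyde 5 (not isolated)
Conditions: O3, CH2Cl2, −78 °C; PPh3, −78 °C → rt; then NaClO2, NaH2PO4, 2-methylbut-2-ene, t-BuOH/H2O, 0 °C → rt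
Reagents that add atoms: ozone, [O-][O+]=O; sodium chlorite, [Na+].[O-]Cl=O
Why: ozonolysis of the terminal alkene with reductive work-up gives aldehyde 5, which is oxidised at once by Pinnick oxidation before it can dehydrate; the carbinol centre is not involved and the acylated arene resists ozone.

Step 4
Reactants: 6 (3R)-3-hydroxy-3-[4-(pivaloyloxy)phenyl]propanoic acid
Product: 7 4-[(4R)-6-oxo-1,3-dioxan-4-yl]phenyl pivalate
Conditions: (CH2O)n, camphor-10-sulfonic acid (5 mol%), CH2Cl2, reflux over 4 Å MS
Reagents that add atoms: paraformaldehyde (formaldehyde), C=O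
Why: acid-catalysed acetalisation of a β-hydroxy acid with formaldehyde to a 1,3-dioxan-4-one; only two oxygens can be bridged, so the acetal position is unambiguous, and the acyloxy group disfavours benzylic ionisation and dehydration.

Step 5
Reactants: 7 4-[(4R)-6-oxo-1,3-dioxan-4-yl]phenyl pivalate
Product: 8 4-[(4R)-6-hydroxy-1,3-dioxan-4-yl]phenyl pivalate (both C6 epimers)
Conditions: i-Bu2AlH (1.1 equiv), CH2Cl2, −78 °C; aq. KNaC4H4O6; used crude
Reagents that add atoms: none
Why: partial reduction of the lactone, an activated acylal-type ester, to the lactol, as established for 1,3-dioxan-4-ones; with one equivalent at −78 °C the hindered aryl pivalate should react much more slowly.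

Step 6
Reactants: 8 4-[(4R)-6-hydroxy-1,3-dioxan-4-yl]phenyl pivalate
Product: 10 4-[(4R)-4H-1,3-dioxin-4-yl]phenyl pivalate, via anomeric mesylate 9 (not isolated)
Conditions: MeSO2Cl, Et3N, CH2Cl2, 0 °C → 40 °C; Et3N-washed silica
Reagents that add atoms: none
Why: dehydration of a 2-deoxy-type lactol through its anomeric mesylate (ionisation assisted by the ring oxygen, then deprotonation by Et3N), the standard glycal-type enol ether synthesis; the only β-hydrogens are on C5, so the 4H-1,3-dioxin is the only possible alkene and the stereocentre is untouched.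

Step 7
Reactants: 11 4-chloro-1-(4-hydroxyphenyl)butan-1-one
Product: 12 4-(4-chlorobutanoyl)phenyl pivalate
Conditions: t-BuCOCl, Et3N, DMAP (cat.), CH2Cl2, 0 °C
Reagents that add atoms: pivaloyl chloride, CC(C)(C)C(=O)Cl
Why: phenol acylation; at 0 °C the amine base does not enolise the ketone towards cyclopropane formation with the γ-chloride.

Step 8
Reactants: 12 4-(4-chlorobutanoyl)phenyl pivalate
Product: 13 4-(4-chloro-2-methylidenebutanoyl)phenyl pivalate
Conditions: (CH2O)n, i-Pr2NH2+ CF3CO2− (1 equiv), CF3CO2H (10 mol%), THF, 65 °C; stored cold with BHT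
Reagents that add atoms: paraformaldehyde (formaldehyde), C=O
Why: Mannich-type α-methylenation of an aryl alkyl ketone (ammonium salt-mediated condensation with formaldehyde, then β-elimination); there is one enolisable position, and the chloride and pivalate are inert to the weakly acidic medium.

Step 9
Reactants: 10 4-[(4R)-4H-1,3-dioxin-4-yl]phenyl pivalate; 13 4-(4-chloro-2-methylidenebutanoyl)phenyl pivalate
Product: 14 (4R,4aS,8aR)-6-(2-chloroethyl)-4,7-bis[4-(pivaloyloxy)phenyl]-4a,8a-dihydro-4H,5H-pyrano[2,3-d][1,3]dioxine
Conditions: Eu(fod)3 (10 mol%; fod = 6,6,7,7,8,8,8-heptafluoro-2,2-dimethyloctane-3,5-dionate), toluene (2 M), BHT (trace), 40 °C; 13 (2 equiv) added in portions; Et3N-washed silica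
Reagents that add atoms: none
Why: This is an inverse-electron-demand oxa-Diels–Alder reaction in which the Eu-bound s-cis enone 13 (O1=C2–C3=C4) reacts through its LUMO with the enol ether C5=C6 of 10 in a concerted, asynchronous [4+2] cycloaddition, C4–C5 forming ahead of O1–C6. The closest known reaction type is the thermal or lanthanide-promoted cycloaddition of α,β-unsaturated ketones and aldehydes with cyclic enol ethers such as dihydropyran and glycals; 10 is a cyclic enol ether of that class whose second ring oxygen lowers its HOMO somewhat, which is why the enone is activated. The dihydropyran ring closes by the cycloaddition itself and is cis-fused to the dioxane because both bonds form on one face of a ring-held Z double bond. Regiochemistry follows from polarisation: the nucleophilic C5 bonds to the methylene terminus C4 and the carbonyl oxygen to the oxygen-bearing C6. C5 (C4a of 14) is set by approach of the enone anti to the allylic aryl group on C7, as additions to glycals go anti to the C3 substituent, and C6 (C8a) follows from suprafacial addition and is removed later. Endo or exo orientation has no stereochemical consequence because C4 is a methylene and O1 bears nothing. The step needs chemoselectivity over hetero-Diels–Alder dimerisation of 13 and over heterolysis of the allylic, benzylic C–O bond of 10; the electron-rich enol ether should outrun the enone C=C, 13 is fed in excess, and the pivaloyloxy group keeps the dioxin aryl ring from stabilising a cation. Absolute configuration comes only from 10.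

Step 10
Reactants: 14 (4R,4aS,8aR)-6-(2-chloroethyl)-4,7-bis[4-(pivaloyloxy)phenyl]-4a,8a-dihydro-4H,5H-pyrano[2,3-d][1,3]dioxine
Product: 15 (4R,4aS,6R,7R,8aR)-6-(2-chloroethyl)-4,7-bis[4-(pivaloyloxy)phenyl]hexahydro-4H-pyrano[2,3-d][1,3]dioxine
Conditions: H2 (3 atm), 5% Rh/Al2O3, EtOAc, rt
Reagents that add atoms: none
Why: heterogeneous syn-hydrogenation of the tetrasubstituted aryl enol ether from the convex face of the cis-fused bicycle (the dioxane ring and the axial acetal oxygen cover the other face) puts the new hydrogens at oxane C2 and C3 cis to the ring-fusion hydrogens, so the aryl group and the chloroethyl arm end cis to the C5 substituent; Rh/Al2O3 is chosen because it seldom cleaves benzylic C–O or C–Cl bonds.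

Step 11
Reactants: 15 (4R,4aS,6R,7R,8aR)-6-(2-chloroethyl)-4,7-bis[4-(pivaloyloxy)phenyl]hexahydro-4H-pyrano[2,3-d][1,3]dioxine
Product: 16 (4R,4aS,6R,7R,8aR)-6-[2-(1-phenyl-1H-tetrazol-5-ylsulfanyl)ethyl]-4,7-bis[4-(pivaloyloxy)phenyl]hexahydro-4H-pyrano[2,3-d][1,3]dioxine
Conditions: sodium 1-phenyl-1H-tetrazole-5-thiolate, NaI (10 mol%), DMF, 60 °C
Reagents that add atoms: sodium 1-phenyl-1H-tetrazole-5-thiolate, [Na+].[S-]c1nnnn1-c1ccccc1
Why: SN2 displacement of the unhindered primary chloride (Finkelstein catalysis) by a soft, weakly basic thiolate; no base is present that could attack the aryl esters.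

Step 12
Reactants: 16 (4R,4aS,6R,7R,8aR)-6-[2-(1-phenyl-1H-tetrazol-5-ylsulfanyl)ethyl]-4,7-bis[4-(pivaloyloxy)phenyl]hexahydro-4H-pyrano[2,3-d][1,3]dioxine
Product: 18 (4R,4aS,6R,7R,8aR)-6-[2-(1-phenyl-1H-tetrazol-5-ylsulfonyl)ethyl]-4,7-bis[4-(pivaloyloxy)phenyl]hexahydro-4H-pyrano[2,3-d][1,3]dioxine, via sulfoxide 17 (not isolated)
Conditions: (NH4)6Mo7O24·4H2O (10 mol%), 30% aq. H2O2, EtOH/THF, 0 °C → rt
Reagents that add atoms: hydrogen peroxide, OO
Why: molybdate-catalysed peroxide oxidation of the sulfide through sulfoxide 17 to the sulfone, the usual preparation of Julia–Kocienski reagents; no alkene or electron-rich arene is present, and the nearly neutral medium spares the acetal and the esters.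

Step 13
Reactants: 18 (4R,4aS,6R,7R,8aR)-6-[2-(1-phenyl-1H-tetrazol-5-ylsulfonyl)ethyl]-4,7-bis[4-(pivaloyloxy)phenyl]hexahydro-4H-pyrano[2,3-d][1,3]dioxine; 2 4-formylphenyl pivalate
Product: 19 (4R,4aS,6S,7R,8aR)-6-{(2E)-3-[4-(pivaloyloxy)phenyl]prop-2-en-1-yl}-4,7-bis[4-(pivaloyloxy)phenyl]hexahydro-4H-pyrano[2,3-d][1,3]dioxine
Conditions: KN(SiMe3)2 (1.1 equiv), DME, −60 °C, 20 min; then 2 (1.3 equiv), −60 °C → rt
Reagents that add atoms: none
Why: Julia–Kocienski olefination: the metalated tetrazolyl sulfone adds to the aromatic aldehyde, and Smiles rearrangement with loss of SO2 and tetrazololate gives the alkene; the sequence favours the E isomer, which is also the conjugated, more stable one, and brief low-temperature metalation spares the pivalates.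

Step 14
Reactants: 19 (4R,4aS,6S,7R,8aR)-6-{(2E)-3-[4-(pivaloyloxy)phenyl]prop-2-en-1-yl}-4,7-bis[4-(pivaloyloxy)phenyl]hexahydro-4H-pyrano[2,3-d][1,3]dioxine
Product: 21 tris-pivalate of the target, (2R,3S,5R)-oxane with (R)-carbinol, via silyl hemiformal 20 (not isolated)
Conditions: Et3SiH (4 equiv), Me3SiOTf (20 mol%), CH2Cl2, −78 °C; aq. NaHCO3; then AcOH/H2O/THF, rt
Reagents that add atoms: none
Why: ionic reduction of a cyclic mixed acetal, as in silane reductions of 2-alkoxytetrahydropyrans: the silyl triflate ionises the bond from C6 to the formal oxygen, because that gives the oxocarbenium ion stabilised by O1 and expels the better leaving group, and hydride makes C6 a methylene; the C7 oxygen is left as silyl hemiformal 20, which loses formaldehyde on mild aqueous work-up, and no stereocentre is formed or touched.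

Step 15
Reactants: 21 tris-pivalate of the target
Product: 22 4-[(1E)-3-{(2R,3S,5R)-5-[(R)-hydroxy(4-hydroxyphenyl)methyl]-2-(4-hydroxyphenyl)oxan-3-yl}prop-1-en-1-yl]phenol (CNP0182155.1)
Conditions: K2CO3 (4 equiv), MeOH/THF, rt; aq. NH4Cl
Reagents that add atoms: none
Why: base-mediated transesterification of three aryl pivalates with methanol; phenoxide is a good leaving group, so carbonate at room temperature suffices, and neither the benzylic C–O bonds nor the E-alkene are affected.

## Compound list

1 | 4-hydroxybenzaldehyde | O=Cc1ccc(O)cc1 | starting material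
2 | 4-formylphenyl pivalate | CC(C)(C)C(=O)Oc1ccc(C=O)cc1 | intermediate
3 | 4-[(1R)-1-(4,4,5,5-tetramethyl-1,3,2-dioxaborolan-2-yloxy)but-3-en-1-yl]phenyl pivalate | C=CC[C@@H](OB1OC(C)(C)C(C)(C)O1)c1ccc(OC(=O)C(C)(C)C)cc1 | intermediate (not isolated)
4 | 4-[(1R)-1-hydroxybut-3-en-1-yl]phenyl pivalate | C=CC[C@@H](O)c1ccc(OC(=O)C(C)(C)C)cc1 | intermediate
5 | 4-[(1R)-1-hydroxy-3-oxopropyl]phenyl pivalate | O=CC[C@@H](O)c1ccc(OC(=O)C(C)(C)C)cc1 | intermediate (not isolated)
6 | (3R)-3-hydroxy-3-[4-(pivaloyloxy)phenyl]propanoic acid | OC(=O)C[C@@H](O)c1ccc(OC(=O)C(C)(C)C)cc1 | intermediate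
7 | 4-[(4R)-6-oxo-1,3-dioxan-4-yl]phenyl pivalate | O=C1C[C@H](c2ccc(OC(=O)C(C)(C)C)cc2)OCO1 | intermediate
8 | 4-[(4R)-6-hydroxy-1,3-dioxan-4-yl]phenyl pivalate (both C6 epimers) | OC1C[C@H](c2ccc(OC(=O)C(C)(C)C)cc2)OCO1 | intermediate
9 | (6R)-6-[4-(pivaloyloxy)phenyl]-1,3-dioxan-4-yl methanesulfonate | CS(=O)(=O)OC1C[C@H](c2ccc(OC(=O)C(C)(C)C)cc2)OCO1 | intermediate (not isolated)
10 | 4-[(4R)-4H-1,3-dioxin-4-yl]phenyl pivalate | C1OC=C[C@H](c2ccc(OC(=O)C(C)(C)C)cc2)O1 | intermediate
11 | 4-chloro-1-(4-hydroxyphenyl)butan-1-one | O=C(CCCCl)c1ccc(O)cc1 | starting material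
12 | 4-(4-chlorobutanoyl)phenyl pivalate | CC(C)(C)C(=O)Oc1ccc(C(=O)CCCCl)cc1 | intermediate
13 | 4-(4-chloro-2-methylidenebutanoyl)phenyl pivalate | C=C(CCCl)C(=O)c1ccc(OC(=O)C(C)(C)C)cc1 | intermediate
14 | (4R,4aS,8aR)-6-(2-chloroethyl)-4,7-bis[4-(pivaloyloxy)phenyl]-4a,8a-dihydro-4H,5H-pyrano[2,3-d][1,3]dioxine | ClCCC1=C(c2ccc(OC(=O)C(C)(C)C)cc2)O[C@@H]2OCO[C@@H](c3ccc(OC(=O)C(C)(C)C)cc3)[C@@H]2C1 | intermediate
15 | (4R,4aS,6R,7R,8aR)-6-(2-chloroethyl)-4,7-bis[4-(pivaloyloxy)phenyl]hexahydro-4H-pyrano[2,3-d][1,3]dioxine | ClCC[C@H]1C[C@H]2[C@H](c3ccc(OC(=O)C(C)(C)C)cc3)OCO[C@H]2O[C@H]1c1ccc(OC(=O)C(C)(C)C)cc1 | intermediate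
16 | (4R,4aS,6R,7R,8aR)-6-[2-(1-phenyl-1H-tetrazol-5-ylsulfanyl)ethyl]-4,7-bis[4-(pivaloyloxy)phenyl]hexahydro-4H-pyrano[2,3-d][1,3]dioxine | c1ccccc1-n1nnnc1SCC[C@H]1C[C@H]2[C@H](c3ccc(OC(=O)C(C)(C)C)cc3)OCO[C@H]2O[C@H]1c1ccc(OC(=O)C(C)(C)C)cc1 | intermediate
17 | sulfoxide of 16 (both sulfur epimers) | c1ccccc1-n1nnnc1S(=O)CC[C@H]1C[C@H]2[C@H](c3ccc(OC(=O)C(C)(C)C)cc3)OCO[C@H]2O[C@H]1c1ccc(OC(=O)C(C)(C)C)cc1 | intermediate (not isolated)
18 | (4R,4aS,6R,7R,8aR)-6-[2-(1-phenyl-1H-tetrazol-5-ylsulfonyl)ethyl]-4,7-bis[4-(pivaloyloxy)phenyl]hexahydro-4H-pyrano[2,3-d][1,3]dioxine | c1ccccc1-n1nnnc1S(=O)(=O)CC[C@H]1C[C@H]2[C@H](c3ccc(OC(=O)C(C)(C)C)cc3)OCO[C@H]2O[C@H]1c1ccc(OC(=O)C(C)(C)C)cc1 | intermediate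
19 | (4R,4aS,6S,7R,8aR)-6-{(2E)-3-[4-(pivaloyloxy)phenyl]prop-2-en-1-yl}-4,7-bis[4-(pivaloyloxy)phenyl]hexahydro-4H-pyrano[2,3-d][1,3]dioxine | CC(C)(C)C(=O)Oc1ccc(/C=C/C[C@H]2C[C@H]3[C@H](c4ccc(OC(=O)C(C)(C)C)cc4)OCO[C@H]3O[C@H]2c2ccc(OC(=O)C(C)(C)C)cc2)cc1 | intermediate
20 | O-(triethylsilyloxymethyl) ether of 21 at the C7 oxygen | CC(C)(C)C(=O)Oc1ccc(/C=C/C[C@H]2C[C@@H]([C@@H](OCO[Si](CC)(CC)CC)c3ccc(OC(=O)C(C)(C)C)cc3)CO[C@H]2c2ccc(OC(=O)C(C)(C)C)cc2)cc1 | intermediate (not isolated)
21 | 4-[(1E)-3-{(2R,3S,5R)-5-[(R)-hydroxy(4-pivaloyloxyphenyl)methyl]-2-(4-pivaloyloxyphenyl)oxan-3-yl}prop-1-en-1-yl]phenyl pivalate | CC(C)(C)C(=O)Oc1ccc(/C=C/C[C@H]2C[C@@H]([C@@H](O)c3ccc(OC(=O)C(C)(C)C)cc3)CO[C@H]2c2ccc(OC(=O)C(C)(C)C)cc2)cc1 | intermediate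
22 | 4-[(1E)-3-{(2R,3S,5R)-5-[(R)-hydroxy(4-hydroxyphenyl)methyl]-2-(4-hydroxyphenyl)oxan-3-yl}prop-1-en-1-yl]phenol | Oc1ccc(/C=C/C[C@H]2C[C@@H]([C@@H](O)c3ccc(O)cc3)CO[C@H]2c2ccc(O)cc2)cc1 | target

## Step count and risks

Total: 15 steps. Longest linear sequence: 13 steps (1 → 2 → 4 → 6 → 7 → 8 → 10 → 14 → 15 → 16 → 18 → 19 → 21 → 22). The ketone arm (11 → 12 → 13) adds two steps, and aldehyde 2 is used twice, in steps 2 and 13.

**Step 9 (key step).** Three things are most likely to go wrong: the cycloaddition may be slow, because the second ring oxygen makes the dioxin a weaker donor than a simple cyclic enol ether; the dioxin may fragment by heterolysis of its allylic, benzylic C–O bond (an ionic retro-[4+2] to an enal and formaldehyde) under the Lewis acid; and the enone may dimerise. Facial selectivity anti to the aryl group could also be incomplete. The fallback forms the same two bonds one after the other and needs no dioxin. It sets out from lactone 7 and enone 13. The lithium enolate of 7 (LiN(i-Pr)2, THF, −78 °C) should add in Michael fashion to 13 anti to the 6-aryl group, the usual sense for 6-substituted 1,3-dioxan-4-one enolates, and trapping with Me3SiCl would give the silyl enol ether lactone (5S,6R)-5-{2-(2-chloroethyl)-3-[4-(pivaloyloxy)phenyl]-3-(trimethylsilyloxy)prop-2-en-1-yl}-6-[4-(pivaloyloxy)phenyl]-1,3-dioxan-4-one F1. Reduction with i-Bu2AlH at −78 °C, with the ketone still masked, would give the corresponding lactol F2. Pyridinium p-toluenesulfonate in CH2Cl2 over molecular sieves would then unmask the ketone and close the 5-oxo lactol by cyclodehydration to the 2-alkoxy-dihydropyran, returning to the route at 14.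

**Step 14.** The acetal may open at the wrong C–O bond (loss of O1 from C6 would unzip the oxane), the formal carbon may be reduced further to a methyl ether on the C7 oxygen, or the oxocarbenium ion may be captured by the styrene (Prins closure) before hydride arrives. The fallback separates hydrolysis from reduction. It sets out from 19: aqueous acetic acid in THF hydrolyses the acetal, whichever bond breaks first, to the C6-hydroxy derivative of 21 (lactol, both anomers) F3, with loss of formaldehyde. Et3SiH and BF3·OEt2 at −78 °C then reduce the lactol, whose hydroxyl is the only leaving group at C6, and the route is rejoined at 21. The lactol is a masked β-hydroxy aldehyde, so this path is kept in reserve.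

**Step 10.** Hydrogen may be delivered to the concave face if the acetal oxygens anchor the substrate to the metal, the hindered tetrasubstituted alkene may reduce slowly, and prolonged exposure may lead to arene saturation or benzylic C–O cleavage. The fallback replaces surface addition by ionic hydrogenation of 14 (Et3SiH, CF3CO2H, CH2Cl2, −40 °C): protonation at C3 from the open face, then hydride delivery to the 2-aryl oxocarbenium ion anti to the new C3 substituent. It sets out from 14, makes no new compound, and returns at 15.

**Step 6.** Lactol 8 may lose formaldehyde through its open form before it is activated, and the dioxin may be consumed by addition to the oxocarbenium ion from which it forms, or by acid on silica. The fallback avoids the free lactol. It sets out from 7: reduction with i-Bu2AlH followed by acetylation in the same flask (Ac2O, pyridine, DMAP) gives the stable (6R)-6-[4-(pivaloyloxy)phenyl]-1,3-dioxan-4-yl acetate F4. Me3SiOTf with i-Pr2NEt then eliminates acetic acid, returning to the route at 10.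

**Step 13.** E-selectivity may be incomplete, and the base or the sulfonyl carbanion may attack an aryl pivalate if metalation is prolonged. For incomplete selectivity, the fallback equilibrates the alkene mixture by reversible thiyl-radical addition (PhSSPh, visible light, CH2Cl2), which drives a 1-aryl-alkene to its E isomer. It sets out from the crude product of step 13, makes no new compound, and returns at 19.

## Further compounds

F1 | step 9 | (5S,6R)-5-{2-(2-chloroethyl)-3-[4-(pivaloyloxy)phenyl]-3-(trimethylsilyloxy)prop-2-en-1-yl}-6-[4-(pivaloyloxy)phenyl]-1,3-dioxan-4-one (enol ether geometry undefined) | ClCCC(C[C@H]1[C@H](c2ccc(OC(=O)C(C)(C)C)cc2)OCOC1=O)=C(O[Si](C)(C)C)c1ccc(OC(=O)C(C)(C)C)cc1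
F2 | step 9 | (5S,6R)-5-{2-(2-chloroethyl)-3-[4-(pivaloyloxy)phenyl]-3-(trimethylsilyloxy)prop-2-en-1-yl}-6-[4-(pivaloyloxy)phenyl]-1,3-dioxan-4-ol (both C4 epimers) | ClCCC(C[C@H]1[C@H](c2ccc(OC(=O)C(C)(C)C)cc2)OCOC1O)=C(O[Si](C)(C)C)c1ccc(OC(=O)C(C)(C)C)cc1
F3 | step 14 | C6-hydroxy derivative of 21 (lactol, both anomers) | CC(C)(C)C(=O)Oc1ccc(/C=C/C[C@H]2C[C@@H]([C@@H](O)c3ccc(OC(=O)C(C)(C)C)cc3)C(O)O[C@H]2c2ccc(OC(=O)C(C)(C)C)cc2)cc1
F0 | step 10 | none | none
F4 | step 6 | (6R)-6-[4-(pivaloyloxy)phenyl]-1,3-dioxan-4-yl acetate (both C4 epimers) | CC(=O)OC1C[C@H](c2ccc(OC(=O)C(C)(C)C)cc2)OCO1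
F0 | step 13 | none | none
A1 | alternative 1 | 1,5-bis[(4R)-4-benzyl-2-oxo-1,3-oxazolidin-3-yl]pentane-1,5-dione | O=C(CCCC(=O)N1[C@H](Cc2ccccc2)COC1=O)N1[C@H](Cc2ccccc2)COC1=O
A2 | alternative 1 | 4-(tert-butyldimethylsilyloxy)benzaldehyde | O=Cc1ccc(O[Si](C)(C)C(C)(C)C)cc1
A3 | alternative 1 | C2-symmetric bis(anti-aldol) adduct of A1 with two A2 | O=C(N1[C@H](Cc2ccccc2)COC1=O)[C@H]([C@@H](O)c1ccc(O[Si](C)(C)C(C)(C)C)cc1)C[C@@H]([C@@H](O)c1ccc(O[Si](C)(C)C(C)(C)C)cc1)C(=O)N1[C@H](Cc2ccccc2)COC1=O
A4 | alternative 2 | C2-ethynyl oxane carrying the silylated arm and the silylated C5 carbinol unit | CC(C)(C)[Si](C)(C)Oc1ccc(/C=C/C[C@H]2C[C@@H]([C@@H](O[Si](C)(C)C(C)(C)C)c3ccc(O[Si](C)(C)C(C)(C)C)cc3)CO[C@H]2C#C)cc1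
A5 | alternative 2 | 2-(trimethylsilyloxy)buta-1,3-diene | C=CC(=C)O[Si](C)(C)C
A6 | alternative 2 | target with ring A as free phenol and three tert-butyldimethylsilyl ethers | CC(C)(C)[Si](C)(C)Oc1ccc(/C=C/C[C@H]2C[C@@H]([C@@H](O[Si](C)(C)C(C)(C)C)c3ccc(O[Si](C)(C)C(C)(C)C)cc3)CO[C@H]2c2ccc(O)cc2)cc1
A7 | alternative 3 | (1E,3Z,6E)-1-methoxy-3-(trimethylsilyloxy)-7-[4-(tert-butyldimethylsilyloxy)phenyl]hepta-1,3,6-triene | CO/C=C/C(O[Si](C)(C)C)=C/C/C=C/c1ccc(O[Si](C)(C)C(C)(C)C)cc1
A8 | alternative 3 | cis-2-aryl-3-cinnamyl-2,3-dihydro-4H-pyran-4-one | CC(C)(C)[Si](C)(C)Oc1ccc(/C=C/C[C@H]2C(=O)C=CO[C@H]2c2ccc(O[Si](C)(C)C(C)(C)C)cc2)cc1
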